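The nucleophile is the charge you have to find for this flask, and my reckoning treats its concentration as nearly constant.

electrophile 35 mM; solid base 42.0 mM; time 40 min

* the concentration of nucleophile at which the part of the electrophile that has reacted at 40 min is just 90%, in mM

    acid set free + free base ⇌ salt of the base, settled at all times (K1 = 72 M⁻¹)
    electrophile + nucleophile → acid set free + product (k2 = 0.11 M⁻¹ min⁻¹)
    nucleophile + acid set free ⇌ protonated nucleophile, settled at all times (K3 = 1500 M⁻¹)
    acid set free → by-product carried off (k4 = 0.0090 min⁻¹)
    solid base ⇌ free base, rate k5*(cs5 - [free base]) while solid is left; crystals form when [free base] > cs5 (cs5 = 5.2 mM, k5 = 0.034 min⁻¹)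

With [nucleophile] frozen, the electrophile decays pseudo-first-order. The run, in slow motion:

1. Before anything happens: held steady, a [nucleophile] of 523 mM gets 90% of the electrophile reacted in 40 min at 0.11 M⁻¹ min⁻¹. Call this the working level, the steady [nucleophile] a run of this length needs.

2. First instants: at the working level, acid set free appears at 2.01 mM min⁻¹. Solid base dissolving into empty solution delivers free base at 0.177 mM min⁻¹, so the acid set free appears about ten times as fast as the free base.

3. Where the acid set free goes: the nucleophile's binding power, K3[nucleophile], is 785, while free base at its solubility offers 0.374. So I count the acid set free as protonated nucleophile, and each electrophile reacted costs two nucleophiles.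

4. Middle: the electrophile's half-life is 12.0 min. By then 17.5 mM of electrophile has reacted, and at two nucleophiles each [nucleophile] has dropped by 35.0 mM. That is far less than the working level, 6.69% of it, so freezing holds.

5. End: the working level must be the average over the run. On the frozen curve, the average amount of electrophile reacted is 21.3 mM. Two nucleophiles each give my charge, 566 mM.

The forecast also says 566 mM, on the ground that “each electrophile reacted uses up about two nucleophiles”.

The simulation gives 566 mM.

At 40.0 min the electrophile's half-life by its step with the nucleophile is 13 min, while the nucleophile's half-life by that same step is 30 h, far longer. Watch the electrophile: at the working level, 68.4% of it is used by 20.0 min, and the simulated flask has used 69.3%.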